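**Assumption:** ubiquinol-6 has no stereocentres (it is achiral), so "single enantiomer" is read as the single all-E (2'E,6'E,10'E,14'E,18'E) geometric isomer encoded in the SMILES.

## Retrosynthetic overview

1. Ubiquinol-6 (15) ⇐ ubiquinone-6 (14) by dithionite reduction; no protecting groups on the ring at any stage after the quinone is made.
2. 14 ⇐ chloromethylquinone 4 + C28 terminal alkyne 13. This is the key step: Zr-catalysed methylalumination then Ni(0) coupling forms C1'–C2', installs the C3' methyl and sets the 2'E olefin in one pot. It replaces the usual Friedel–Crafts or aryl-metal prenylation.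
3. 13 ⇐ C24 (E)-alkenyl iodide 10 + homopropargylzinc from 11 (Pd alkyl–alkenyl Negishi coupling); 10 ⇐ C23 alkyne 8 by a second methylalumination/iodinolysis, which sets 6'E.
4. 8 ⇐ all-E geranylgeranyl bromide 6 (supplies 10'E, 14'E, 18'E) + lithiated TMS-propyne 7; 4 ⇐ 2,3,4,5-tetramethoxytoluene 1 by chloromethylation and CAN oxidation.
5. Rings: none is formed; the only ring (the benzenoid core) is bought intact in 1.

## Route

**Step 1**
Reactants: 1, 2,3,4,5-tetramethoxytoluene; 2, paraformaldehyde
Product: 3, 1-(chloromethyl)-2,3,4,5-tetramethoxy-6-methylbenzene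
Conditions: (CH2O)n, conc. HCl, dioxane, 40 °C
Reagents that add atoms: formaldehyde (C=O); hydrogen chloride (Cl)
Why: Blanc chloromethylation (electrophilic aromatic substitution) of a very electron-rich arene whose only free position is C6, so regiochemistry is unambiguous.

**Step 2**
Reactants: 3, 1-(chloromethyl)-2,3,4,5-tetramethoxy-6-methylbenzene
Product: 4, 2-(chloromethyl)-5,6-dimethoxy-3-methyl-1,4-benzoquinone
Conditions: CAN (2.5 equiv), MeCN/H2O, 0 °C, 10 min
Reagents that add atoms: water (O); the two quinone oxygens come from water and two MeOH are lost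
Why: CAN oxidative demethylation of the para-disposed methoxy pair gives the p-quinone; the reaction is fast at 0 °C, so the benzylic chloride is not solvolysed, and it becomes a robust chloromethylquinone once the ring is oxidised.

**Step 3**
Reactants: 5, (2E,6E,10E)-geranylgeraniol
Product: 6, (2E,6E,10E)-geranylgeranyl bromide
Conditions: PBr3 (0.4 equiv), Et2O, −10 °C; used crude
Reagents that add atoms: phosphorus tribromide, BrP(Br)Br (Br)
Why: SN2 bromination of a primary allylic alcohol at low temperature proceeds without allylic transposition or E/Z scrambling.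

**Step 4**
Reactants: 6, geranylgeranyl bromide; 7, 1-(trimethylsilyl)propyne
Product: 8, (5E,9E,13E)-6,10,14,18-tetramethylnonadeca-5,9,13,17-tetraen-1-yne
Conditions: 7, n-BuLi, THF, −78 °C; then 6, −78 → −20 °C; then NaOMe, MeOH, rt (one pot)
Reagents that add atoms: 1-(trimethylsilyl)propyne, CC#C[Si](C)(C)C (its C3 unit is retained; TMS is lost)
Why: Propargylic SN2 alkylation of the primary allylic bromide by lithiated TMS-propyne (α-attack, no SN2'), followed by methoxide protodesilylation; the three existing E olefins are untouched.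

**Step 5**
Reactants: 8, C23 tetraenyne; 9, trimethylaluminium
Product: 10, (1E,5E,9E,13E)-1-iodo-2,6,10,14,18-pentamethylnonadeca-1,5,9,13,17-pentaene
Conditions: Me3Al (2 equiv), Cp2ZrCl2 (0.25 equiv), (CH2Cl)2, rt; then I2, THF, −30 → 0 °C
Reagents that add atoms: trimethylaluminium, C[Al](C)C (CH3); iodine, II (I)
Why: Negishi Zr-catalysed carboalumination adds Me–Al syn across the terminal alkyne (Me to the internal carbon), and iodinolysis with retention gives the (E)-alkenyl iodide (≥97:3), setting the future 6'E olefin.

**Step 6**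
Reactants: 10, C24 (E)-alkenyl iodide; 11, (4-bromobut-1-yn-1-yl)trimethylsilane
Product: 12, trimethyl[(5E,9E,13E,17E)-6,10,14,18,22-pentamethyltricosa-5,9,13,17,21-pentaen-1-yn-1-yl]silane
Conditions: 11, Zn dust (I2 cat.), DMA, 70 °C; then 10, PdCl2(dppf) (3 mol %), THF/DMA, rt
Reagents that add atoms: (4-bromobut-1-yn-1-yl)trimethylsilane, C[Si](C)(C)C#CCCBr (the TMS-butynyl unit)
Why: Pd-catalysed alkyl–alkenyl Negishi coupling of a homopropargylzinc with an alkenyl iodide gives the 1,5-enyne with complete retention of the E geometry.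

**Step 7**
Reactants: 12, TMS-protected C28 pentaenyne
Product: 13, (5E,9E,13E,17E)-6,10,14,18,22-pentamethyltricosa-5,9,13,17,21-pentaen-1-yne
Conditions: K2CO3, MeOH/THF, rt
Reagents that add atoms: none
Why: Mild base-mediated protodesilylation of the alkynylsilane; the isolated trisubstituted olefins are inert.

**Step 8**
Reactants: 13, C28 pentaenyne; 9, trimethylaluminium; 4, chloromethylquinone
Product: 14, ubiquinone-6 (2,3-dimethoxy-5-methyl-6-[(2E,6E,10E,14E,18E)-3,7,11,15,19,23-hexamethyltetracosa-2,6,10,14,18,22-hexaenyl]-1,4-benzoquinone)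
Conditions: Me3Al (2 equiv), Cp2ZrCl2 (0.25 equiv), (CH2Cl)2, rt; evaporate excess Me3Al, THF; then 4, Ni(0) [NiCl2(PPh3)2/2 n-BuLi, 3 mol %], −20 °C → rt
Reagents that add atoms: trimethylaluminium, C[Al](C)C (CH3); compound 4 (whole quinone–CH2 unit, minus Cl)
Why: Tandem Negishi carboalumination / Ni(0) cross-coupling of the (E)-alkenylalane with the allylic-type chloride of the quinone; the coupling is faster than carbonyl addition, and syn Me–Al addition with retention in the coupling sets 2'E.

**Step 9**
Reactants: 14, ubiquinone-6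
Product: 15, ubiquinol-6 (target)
Conditions: Na2S2O4 (excess), degassed Et2O/H2O, rt, Ar; isolate and store under Ar
Reagents that add atoms: none
Why: Dithionite reduction of the p-quinone to the hydroquinone (two-electron, two-proton); the olefins and methoxy groups are unaffected.

## Compound list

1 | 2,3,4,5-tetramethoxytoluene | COc1cc(C)c(OC)c(OC)c1OC | starting material
2 | paraformaldehyde (as formaldehyde) | C=O | starting material
3 | 1-(chloromethyl)-2,3,4,5-tetramethoxy-6-methylbenzene | COc1c(C)c(CCl)c(OC)c(OC)c1OC | intermediate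
4 | 2-(chloromethyl)-5,6-dimethoxy-3-methyl-1,4-benzoquinone | COC1=C(OC)C(=O)C(CCl)=C(C)C1=O | intermediate
5 | (2E,6E,10E)-geranylgeraniol | OC/C=C(\C)CC/C=C(\C)CC/C=C(\C)CCC=C(C)C | starting material
6 | (2E,6E,10E)-geranylgeranyl bromide | BrC/C=C(\C)CC/C=C(\C)CC/C=C(\C)CCC=C(C)C | intermediate
7 | 1-(trimethylsilyl)propyne | CC#C[Si](C)(C)C | starting material
8 | (5E,9E,13E)-6,10,14,18-tetramethylnonadeca-5,9,13,17-tetraen-1-yne | C#CCC/C=C(\C)CC/C=C(\C)CC/C=C(\C)CCC=C(C)C | intermediate
9 | trimethylaluminium | C[Al](C)C | starting material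
10 | (1E,5E,9E,13E)-1-iodo-2,6,10,14,18-pentamethylnonadeca-1,5,9,13,17-pentaene | I/C=C(\C)CC/C=C(\C)CC/C=C(\C)CC/C=C(\C)CCC=C(C)C | intermediate
11 | (4-bromobut-1-yn-1-yl)trimethylsilane | C[Si](C)(C)C#CCCBr | starting material
12 | trimethyl[(5E,9E,13E,17E)-6,10,14,18,22-pentamethyltricosa-5,9,13,17,21-pentaen-1-yn-1-yl]silane | C[Si](C)(C)C#CCC/C=C(\C)CC/C=C(\C)CC/C=C(\C)CC/C=C(\C)CCC=C(C)C | intermediate
13 | (5E,9E,13E,17E)-6,10,14,18,22-pentamethyltricosa-5,9,13,17,21-pentaen-1-yne | C#CCC/C=C(\C)CC/C=C(\C)CC/C=C(\C)CC/C=C(\C)CCC=C(C)C | intermediate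
14 | ubiquinone-6 | COC1=C(OC)C(=O)C(C/C=C(\C)CC/C=C(\C)CC/C=C(\C)CC/C=C(\C)CC/C=C(\C)CCC=C(C)C)=C(C)C1=O | intermediate
15 | ubiquinol-6 | COc1c(O)c(C)c(C/C=C(\C)CC/C=C(\C)CC/C=C(\C)CC/C=C(\C)CC/C=C(\C)CCC=C(C)C)c(O)c1OC | target

## Summary

Total step count: 9.
Longest linear sequence: 7 (steps 3 → 9, from geranylgeraniol); the quinone branch (steps 1–2) joins at step 8.

Three steps most likely to fail, each with a fallback that changes the approach:

1. **Step 8** (alkenylalane + unprotected chloromethylquinone). Risks are attack or reduction at the quinone and a few percent of the carboalumination regioisomer. Fallback: reverse the polarity and drop the quinone electrophile. Quench the alkenylalane from 13 with I2 to the (E)-alkenyl iodide, Pd-couple it with the benzylic zinc chloride made from 3 (Zn insertion), then CAN oxidation to 14 and dithionite reduction.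
2. **Step 6** (alkyl–alkenyl Negishi coupling). Risks are sluggish zinc insertion, β-hydride elimination or isomerisation, and homocoupling. Fallback: replace the sp3–sp2 coupling with iterative sp3–sp3 homologation. Trap the alkenylalane from 8 with paraformaldehyde to give all-E geranylfarnesol, convert it to the bromide, and alkylate lithiated TMS-propyne again (then desilylate) to reach 13.
3. **Step 2** (CAN oxidation of the benzylic chloride). Risks are o-quinone formation and hydrolysis of the chloride. Fallback: avoid the quinone and CAN altogether. Reductively acetylate commercial 2,3-dimethoxy-5-methyl-1,4-benzoquinone (Zn, Ac2O), chloromethylate the diacetate, Ni-couple that benzylic chloride with the alkenylalane from 13, and cleave the acetates (K2CO3/MeOH under Ar) to give 15 directly.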